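## The problem

The target, (2S,3S,5R)-5-allyl-5,7-dimethoxy-3-methyl-2-(3,4,5-trimethoxyphenyl)-3,5-dihydro-1-benzofuran-6(2H)-one (21), is a dihydrofuran fused through C3a–C7a to a cyclohexa-2,4-dienone. Every carbon of the six-membered ring except C4 is substituted: a ketone at C6, the enol-ether oxygen O1 on C7a, a methoxy group on C7, and a quaternary C5 carrying both a methoxy and an allyl group. C2 and C3 are neighbours and trans; once C2 is fixed, C3 will settle trans to the aryl group if it is made epimerisable. C5 lies on the far side of a flat dienone, trans to C3 across the C3a=C4 bond, so neither C2 nor C3 can bias it and a reagent has to set it. The 6-allyl-6-methoxy-dienone is the fragile part: on warming it can re-aromatise by retro-Claisen shift to an aryl allyl ether or pass its allyl group to C3a by Cope shift, and in acid the C2–O1 bond, a benzylic ether (later a vinylogous benzylic ester), can ionise. The dienone should therefore be made last, cold and near neutrality, and the allyl group rules out any late hydrogenation. There is also a regiochemical trap: when a C6 phenol of this series is oxidised in an alcohol, the nucleophile is expected at the oxygen-bearing C7 or the para carbon C3a, not at C5, so C5 is better built by addition to a carbonyl group. The feature that opens the bicyclic core is that C3, C3a and the carbon of the C3 methyl group stand in the same relation as C3, C4a and the carbonyl carbon C4 of a 2-arylchroman-4-one: a flavanone contracted by one ring atom, with the extruded carbon left on C3, is the 2-aryl-3-methyl-dihydrobenzofuran.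

## Retrosynthesis

**C5–OCH3.** The O–CH3 bond of 21 is cut first, leading to the tertiary ketol 20. The neighbouring cut, forming the C5–O bond by letting an alcohol add to an oxidised phenol, would put the nucleophile on C7 or C3a. Methylating an existing C5–OH has no regiochemical question. The forward step must avoid a free alkoxide, which could trigger an oxy-Cope or ketol shift.

**C5–allyl.** Cutting the C5–CH2 bond of 20 gives the ortho-quinone 18 and allyltributylstannane 19. Of the two carbonyl groups of 18, C6 is a vinylogous ester (O1–C7a=C7–C6=O) and is deactivated, so C5 is the electrophilic one. Delivering the allyl group from O6 by a Claisen shift would have to dearomatise ring A and runs uphill. The precursor is flat at C5, so this step must create the C5 stereocentre under control of a chiral Lewis acid.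

**C5=O.** The C5 oxygen of 18 is taken back to a C–H bond in phenol 17. In 17 the para position (C3a) is blocked and C5 is the only unsubstituted ortho carbon, so a radical ortho-oxidation has one place to go. Carrying this oxygen from the start would need a tetra-oxygenated acetophenone and two orthogonal protecting groups.

**O6 protection.** Phenol 17 comes from its benzyl ether 16. Benzyl is chosen because it survives base, hydride, light and the palladium-catalysed arylation, and is removed before any alkene is present.

**C3 methyl.** The methyl group of 16 is the reduced form of the ester carbon of 13, through alcohol 14 and tosylate 15. The ester is kept until then because it is the direct product of the ring contraction and because it makes C3 epimerisable, which is how the trans relationship is secured.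

**C3–C3a (key cut).** Ester 13 is traced to the 3-diazoflavanone 10 by reversing a 1,2-shift of the aryl carbon: the C3–C3a bond is opened and the ester carbon is put back into the ring as C4. Closing the dihydrofuran at O1–C2 or O1–C7a instead would require C2 and C3 to be set together in an open chain. Here only C2 is set, on a flat chromone, and C3 follows from it.

**Diazo group.** Diazo ketone 10 comes from flavanone 8 by acylative activation (via 9) and diazo transfer. The forward reaction must keep the enolate cold and short-lived so that the pyranone does not open at C2.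

**C2–aryl.** Flavanone 8 is cut at the C2–aryl bond to chromone 6 and boronic acid 7. A catalytic asymmetric conjugate addition under base-free conditions sets C2 and cannot racemise it by ring opening.

**Chromone.** Chromone 6 is cut at O1–C2 and C2–C3 to acetophenone 3 and the one-carbon unit 4, through enaminone 5. Acetophenone 3 comes from gallacetophenone 1 by two selective O-alkylations via 2, which rely on the acidity order of its three hydroxyl groups.

## Roads not taken

**Alternative 1:** A cyclobutenone cascade would build both rings at once. The cuts are C3a–C7a, C6–C7 and C5–C6. On heating, cyclobutenone A1 opens to a vinylketene, which adds across its tethered ethynyl ether; the new vinylcyclobutenone reopens and closes by six-electron electrocyclisation to dienone A2. The merit is real: C5 arrives with its methoxy and allyl groups already attached, so no aromatic ring has to be dearomatised and the three-step quinone endgame of the chosen plan (steps 11–13) would be unnecessary. The weak points are these. A2 lacks the C7 methoxy group, because C7 derives from the terminal alkyne carbon, so a sensitive dienone would have to be oxygenated at the end. The C5 configuration is not transferred: the sp3 carbon of A1 becomes trigonal in the vinylketene and is re-created in the electrocyclisation without bias, so both C5 epimers are expected. The tether in A1 is a benzylic alkynyl ether, a class prone to sigmatropic rearrangement near ambient temperature, and the anti stereodiad must be made separately. The chosen plan spends more steps at the end but works throughout with stable intermediates and has a reagent-based handle on C5.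

**Alternative 2:** Here the O1–C7a bond is cut. Two-electron oxidation of catechol A3 to its ortho-quinone lets the side-chain hydroxyl add at C7a in a 5-exo conjugate addition, and a second oxidation gives the bicyclic quinone A4. A4 is the same compound as 18, so from there the two plans are identical. This road is shorter at the end, since it needs no phenol protecting group and no separate ortho-oxidation, which is a genuine advantage. Against it, both C2 and C3 must be set in the open-chain precursor A3 by two independent operations, whereas the chosen plan sets C2 by one catalytic step and lets C3 equilibrate. The first-formed monocyclic quinone also has its benzylic C–H para to a carbonyl and can tautomerise to a quinone methide before the hydroxyl adds, which would erase C3. In the chosen plan the same risk exists for 18, but the oxygen ring is already closed and the quinone is consumed at once.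

**Alternative 3:** Here the O1–C2 bond is cut. Asymmetric hydrogenation of a trisubstituted stilbene sets C3 in A5; oxidation of its 4-alkyl-2,6-dimethoxyphenol to the para-quinone methide lets the ortho-phenol oxygen add to the methide carbon (5-exo), giving A6 with the aryl group trans to the methyl group. Methylation of the phenol and removal of the methoxymethyl group would then give 17, where this road meets the chosen one. It is probably a step or two shorter to 17 and needs only one catalyst-controlled centre, as the chosen plan does. Its risks are a hydrogenation of a hindered, ortho-oxygenated alkene that must deliver high enantiopurity, a chemoselective oxidation in the presence of a second electron-rich phenol, and a C2 configuration fixed in the cyclisation with no means of later correction. The chosen plan sets against this a well-charted conjugate arylation of a flat chromone and an ester at C3 through which the trans relationship can be restored by equilibration.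

Key step: step 6

Remark on the chemistry: the ligand antipodes named in steps 4 and 12 are assigned by analogy with the known facial preference of these catalyst families; if a first run shows the opposite sense, the mirror-image ligand is used and nothing else changes.

## Route

Step 1
Reactants: 1 gallacetophenone (1-(2,3,4-trihydroxyphenyl)ethan-1-one)
Product: 2 1-[4-(benzyloxy)-2,3-dihydroxyphenyl]ethan-1-one
Conditions: BnBr (1.0 equiv), NaHCO3, NaI (cat.), DMF, 40 °C
Reagents that add atoms: benzyl bromide, BrCc1ccccc1
Why: Williamson etherification; the 4-OH, para to the acetyl group, is the most acidic, while the 2-OH is tied up in a hydrogen bond to the carbonyl and the 3-OH is less acidic, so a weak base and one equivalent of halide should alkylate O4 only.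

Step 2
Reactants: 2 1-[4-(benzyloxy)-2,3-dihydroxyphenyl]ethan-1-one
Product: 3 1-[4-(benzyloxy)-2-hydroxy-3-methoxyphenyl]ethan-1-one
Conditions: MeI (1.1 equiv), K2CO3 (1.0 equiv), acetone, 20–40 °C
Reagents that add atoms: iodomethane, CI
Why: Williamson methylation; of the two remaining hydroxyls the chelated 2-OH is much the poorer nucleophile, so one equivalent of MeI should go to O3.

Step 3
Reactants: 3 1-[4-(benzyloxy)-2-hydroxy-3-methoxyphenyl]ethan-1-one; 4 N,N-dimethylformamide dimethyl acetal
Product: 6 7-(benzyloxy)-8-methoxy-4H-chromen-4-one, via enaminone 5 (not isolated)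
Conditions: 4 (2 equiv), toluene, 100 °C; then conc. HCl, CH2Cl2, 40 °C
Reagents that add atoms: N,N-dimethylformamide dimethyl acetal (4), COC(OC)N(C)C
Why: Enaminone condensation at the acetyl methyl group followed by acid-induced addition–elimination of the phenol with loss of dimethylamine, the standard chromone synthesis from 2-hydroxyacetophenones; the benzyl ether is stable to both stages.

Step 4
Reactants: 6 7-(benzyloxy)-8-methoxy-4H-chromen-4-one; 7 (3,4,5-trimethoxyphenyl)boronic acid
Product: 8 (2S)-7-(benzyloxy)-8-methoxy-2-(3,4,5-trimethoxyphenyl)-2,3-dihydro-4H-chromen-4-one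
Conditions: Pd(OCOCF3)2 (5 mol %), (R)-4-tert-butyl-2-(pyridin-2-yl)-4,5-dihydrooxazole (6 mol %), NH4PF6 (30 mol %), H2O (5 equiv), ClCH2CH2Cl, 60 °C
Reagents that add atoms: (3,4,5-trimethoxyphenyl)boronic acid (7), COc1cc(B(O)O)cc(OC)c1OC
Why: Catalytic asymmetric conjugate addition of an arylboronic acid to a chromone with a cationic divalent palladium pyridine–oxazoline catalyst; the ligand decides which face of C2 receives the aryl group. The medium contains no base, so the flavanone cannot racemise by opening to the chalcone.

Step 5
Reactants: 8 (2S)-7-(benzyloxy)-8-methoxy-2-(3,4,5-trimethoxyphenyl)-2,3-dihydro-4H-chromen-4-one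
Product: 10 (2R)-7-(benzyloxy)-3-diazo-8-methoxy-2-(3,4,5-trimethoxyphenyl)-2,3-dihydro-4H-chromen-4-one, via trifluoroacetyl ketone 9 (not isolated)
Conditions: LiN(SiMe3)2, THF, −78 °C; CF3CO2CH2CF3, −78 °C; aq. HCl work-up; then MsN3, Et3N, H2O (1 equiv), MeCN, 20 °C
Reagents that add atoms: methanesulfonyl azide, CS(=O)(=O)N=[N+]=[N-]
Why: Detrifluoroacetylative diazo transfer (a Regitz-type transfer to an activated 1,3-dicarbonyl): the kinetic enolate is C-acylated at −78 °C, and the acidic diketone then takes the diazo group under mild amine base with loss of the trifluoroacetyl group. The short enolate lifetime at low temperature holds back E1cB opening at C2; the descriptor changes to R only because the diazo carbon outranks the aryl group.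

Step 6
Reactants: 10 (2R)-7-(benzyloxy)-3-diazo-8-methoxy-2-(3,4,5-trimethoxyphenyl)-2,3-dihydro-4H-chromen-4-one
Product: 13 methyl (2S,3S)-6-(benzyloxy)-7-methoxy-2-(3,4,5-trimethoxyphenyl)-2,3-dihydro-1-benzofuran-3-carboxylate, via ketene 11 (not isolated), via cis ester 12 (not isolated)
Conditions: hν (365 nm), degassed MeOH/THF, 0–20 °C; then NaOMe (0.2 equiv), MeOH, 20 °C
Reagents that add atoms: methanol, CO
Why: Direct excitation of the diazo ketone expels N2 and, because the six-membered ring holds the C=O and C=N2 groups s-Z, the aryl carbon C4a shifts from the carbonyl carbon to C3 in concert with nitrogen loss (Wolff rearrangement), forging the C3–C3a bond and leaving the old carbonyl carbon as a ketene exocyclic to the new ring. The closest known reaction type is the photochemical Wolff ring contraction of cyclic 2-diazo ketones in alcohols, which includes 3-diazochroman-4-ones going to dihydrobenzofuran-3-carboxylates. The dihydrofuran ring is therefore not closed by a cyclisation but arises by contraction of the pyranone through a 1,2-shift, so no ring-closure trajectory has to be met. Methanol adds to ketene 11 and the ester enol is protonated at C3 mainly from the face away from the C2 aryl group, which gives cis ester 12 first. The new stereocentre C3 is then placed under thermodynamic control: catalytic NaOMe epimerises it through the ester enolate until the ester is trans to the aryl group on C2, which is the controlling element. C2 is a spectator sp3 carbon throughout, and opening of the ester enolate by loss of O1 would be the reverse of a 5-endo-trig closure and is not expected. The selectivity needed is rearrangement over the carbene side reactions (1,2-hydride shift from C2 to the flavone, insertion into the O–H bond of methanol); it is secured by the locked s-Z geometry, the high migratory aptitude of the aryl carbon, and unsensitised irradiation without a metal carbenoid catalyst.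

Step 7
Reactants: 13 methyl (2S,3S)-6-(benzyloxy)-7-methoxy-2-(3,4,5-trimethoxyphenyl)-2,3-dihydro-1-benzofuran-3-carboxylate
Product: 14 [(2S,3R)-6-(benzyloxy)-7-methoxy-2-(3,4,5-trimethoxyphenyl)-2,3-dihydro-1-benzofuran-3-yl]methanol
Conditions: LiAlH4, THF, 0 °C
Reagents that add atoms: none
Why: Hydride reduction of an ester to the primary alcohol; ethers and both stereocentres are untouched, and C3 is no longer acidic afterwards (the descriptor changes to R by priority only).

Step 8
Reactants: 14 [(2S,3R)-6-(benzyloxy)-7-methoxy-2-(3,4,5-trimethoxyphenyl)-2,3-dihydro-1-benzofuran-3-yl]methanol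
Product: 15 [(2S,3R)-6-(benzyloxy)-7-methoxy-2-(3,4,5-trimethoxyphenyl)-2,3-dihydro-1-benzofuran-3-yl]methyl 4-methylbenzenesulfonate
Conditions: TsCl, Et3N, DMAP (cat.), CH2Cl2, 0–20 °C
Reagents that add atoms: p-toluenesulfonyl chloride, Cc1ccc(cc1)S(Cl)(=O)=O
Why: Sulfonylation of an unhindered primary alcohol; no stereocentre is involved.

Step 9
Reactants: 15 [(2S,3R)-6-(benzyloxy)-7-methoxy-2-(3,4,5-trimethoxyphenyl)-2,3-dihydro-1-benzofuran-3-yl]methyl 4-methylbenzenesulfonate
Product: 16 (2S,3S)-6-(benzyloxy)-7-methoxy-3-methyl-2-(3,4,5-trimethoxyphenyl)-2,3-dihydro-1-benzofuran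
Conditions: LiEt3BH, THF, 0–20 °C
Reagents that add atoms: none
Why: SN2 displacement of a primary tosylate by hydride, the standard deoxygenation of a primary alcohol; the reaction takes place one carbon away from C3, whose configuration is unchanged.

Step 10
Reactants: 16 (2S,3S)-6-(benzyloxy)-7-methoxy-3-methyl-2-(3,4,5-trimethoxyphenyl)-2,3-dihydro-1-benzofuran
Product: 17 (2S,3S)-7-methoxy-3-methyl-2-(3,4,5-trimethoxyphenyl)-2,3-dihydro-1-benzofuran-6-ol
Conditions: H2 (1 atm), 10 % Pd/C, EtOAc, 20 °C, stopped after one equivalent
Reagents that add atoms: none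
Why: Hydrogenolysis of a benzyl aryl ether; the primary benzyl group should be cleaved well before the hindered, ring-bound secondary benzylic C2–O1 bond, and no alkene is yet present.

Step 11
Reactants: 17 (2S,3S)-7-methoxy-3-methyl-2-(3,4,5-trimethoxyphenyl)-2,3-dihydro-1-benzofuran-6-ol
Product: 18 (2S,3S)-7-methoxy-3-methyl-2-(3,4,5-trimethoxyphenyl)-2,3-dihydro-1-benzofuran-5,6-dione
Conditions: ON(SO3K)2 (2.5 equiv), KH2PO4 buffer, acetone/H2O, 0 °C; used at once
Reagents that add atoms: potassium nitrosodisulfonate (Fremy's salt), [K+].[K+].[O]N(S(=O)(=O)[O-])S(=O)(=O)[O-]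
Why: Teuber oxidation: the phenoxyl radical is trapped by a second nitrosodisulfonate radical at the free ortho carbon C5 (the para carbon C3a is blocked) and loss of imidodisulfonate gives the ortho-quinone. The buffered, cold medium and immediate use are meant to keep the C3–H from tautomerising towards a quinone methide.

Step 12
Reactants: 18 (2S,3S)-7-methoxy-3-methyl-2-(3,4,5-trimethoxyphenyl)-2,3-dihydro-1-benzofuran-5,6-dione; 19 allyltributylstannane
Product: 20 (2S,3S,5R)-5-allyl-5-hydroxy-7-methoxy-3-methyl-2-(3,4,5-trimethoxyphenyl)-3,5-dihydro-1-benzofuran-6(2H)-one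
Conditions: 19 (1.5 equiv), Sc(OTf)3 (10 mol %), 2,6-bis[(3aS,8aR)-3a,8a-dihydro-8H-indeno[1,2-d]oxazol-2-yl]pyridine (12 mol %), 4 Å MS, CH2Cl2, −78 to −40 °C; aq. NaHCO3
Reagents that add atoms: allyltributylstannane (19), C=CC[Sn](CCCC)(CCCC)CCCC
Why: Proposed new method: the 1,2-dicarbonyl unit of 18 should chelate the trivalent scandium–pybox complex as isatins and glyoxamides do, activating the more electrophilic C5 carbonyl (C6 is a vinylogous ester through O1–C7a=C7 and is deactivated) and exposing one of its faces to the allylstannane, so that the catalyst and not the remote C2/C3 centres decides the configuration at C5; the closest known reaction types are the Lewis-acid-mediated 1,2-allylation of ortho-quinones by allylstannanes and the Sc(OTf)3–pybox-catalysed enantioselective allylation of isatins.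

Step 13
Reactants: 20 (2S,3S,5R)-5-allyl-5-hydroxy-7-methoxy-3-methyl-2-(3,4,5-trimethoxyphenyl)-3,5-dihydro-1-benzofuran-6(2H)-one
Product: 21 (2S,3S,5R)-5-allyl-5,7-dimethoxy-3-methyl-2-(3,4,5-trimethoxyphenyl)-3,5-dihydro-1-benzofuran-6(2H)-one
Conditions: MeI (excess), Ag2O, 4 Å MS, CH2Cl2, 20 °C, dark
Reagents that add atoms: iodomethane, CI
Why: Purdie methylation of the acidic α-ketol hydroxyl; no free alkoxide is formed, which avoids anionic oxy-Cope and ketol shifts, and ambient temperature avoids the retro-Claisen and Cope shifts of the product. C5 is not touched, so its configuration is carried over.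

## Compound list

1 | gallacetophenone (1-(2,3,4-trihydroxyphenyl)ethan-1-one) | CC(=O)c1ccc(O)c(O)c1O | starting material
2 | 1-[4-(benzyloxy)-2,3-dihydroxyphenyl]ethan-1-one | CC(=O)c1ccc(OCc2ccccc2)c(O)c1O | intermediate
3 | 1-[4-(benzyloxy)-2-hydroxy-3-methoxyphenyl]ethan-1-one | CC(=O)c1ccc(OCc2ccccc2)c(OC)c1O | intermediate
4 | N,N-dimethylformamide dimethyl acetal | COC(OC)N(C)C | starting material
5 | (2E)-1-[4-(benzyloxy)-2-hydroxy-3-methoxyphenyl]-3-(dimethylamino)prop-2-en-1-one | CN(C)/C=C/C(=O)c1ccc(OCc2ccccc2)c(OC)c1O | intermediate
6 | 7-(benzyloxy)-8-methoxy-4H-chromen-4-one | COc1c(OCc2ccccc2)ccc2c(=O)ccoc12 | intermediate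
7 | (3,4,5-trimethoxyphenyl)boronic acid | COc1cc(B(O)O)cc(OC)c1OC | starting material
8 | (2S)-7-(benzyloxy)-8-methoxy-2-(3,4,5-trimethoxyphenyl)-2,3-dihydro-4H-chromen-4-one | COc1c(OCc2ccccc2)ccc2c1O[C@H](c1cc(OC)c(OC)c(OC)c1)CC2=O | intermediate
9 | (2S)-7-(benzyloxy)-8-methoxy-3-(trifluoroacetyl)-2-(3,4,5-trimethoxyphenyl)-2,3-dihydro-4H-chromen-4-one (C3 epimers and enol) | COc1c(OCc2ccccc2)ccc2c1O[C@H](c1cc(OC)c(OC)c(OC)c1)C(C(=O)C(F)(F)F)C2=O | intermediate
10 | (2R)-7-(benzyloxy)-3-diazo-8-methoxy-2-(3,4,5-trimethoxyphenyl)-2,3-dihydro-4H-chromen-4-one | COc1c(OCc2ccccc2)ccc2c1O[C@H](c1cc(OC)c(OC)c(OC)c1)C(=[N+]=[N-])C2=O | intermediate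
11 | (2R)-6-(benzyloxy)-7-methoxy-3-(oxomethylidene)-2-(3,4,5-trimethoxyphenyl)-2,3-dihydro-1-benzofuran (ketene) | COc1c(OCc2ccccc2)ccc2c1O[C@H](c1cc(OC)c(OC)c(OC)c1)C2=C=O | intermediate
12 | methyl (2S,3R)-6-(benzyloxy)-7-methoxy-2-(3,4,5-trimethoxyphenyl)-2,3-dihydro-1-benzofuran-3-carboxylate (cis) | COc1c(OCc2ccccc2)ccc2c1O[C@H](c1cc(OC)c(OC)c(OC)c1)[C@@H]2C(=O)OC | intermediate
13 | methyl (2S,3S)-6-(benzyloxy)-7-methoxy-2-(3,4,5-trimethoxyphenyl)-2,3-dihydro-1-benzofuran-3-carboxylate (trans) | COc1c(OCc2ccccc2)ccc2c1O[C@H](c1cc(OC)c(OC)c(OC)c1)[C@H]2C(=O)OC | intermediate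
14 | [(2S,3R)-6-(benzyloxy)-7-methoxy-2-(3,4,5-trimethoxyphenyl)-2,3-dihydro-1-benzofuran-3-yl]methanol | COc1c(OCc2ccccc2)ccc2c1O[C@H](c1cc(OC)c(OC)c(OC)c1)[C@H]2CO | intermediate
15 | [(2S,3R)-6-(benzyloxy)-7-methoxy-2-(3,4,5-trimethoxyphenyl)-2,3-dihydro-1-benzofuran-3-yl]methyl 4-methylbenzenesulfonate | COc1c(OCc2ccccc2)ccc2c1O[C@H](c1cc(OC)c(OC)c(OC)c1)[C@H]2COS(=O)(=O)c1ccc(C)cc1 | intermediate
16 | (2S,3S)-6-(benzyloxy)-7-methoxy-3-methyl-2-(3,4,5-trimethoxyphenyl)-2,3-dihydro-1-benzofuran | COc1c(OCc2ccccc2)ccc2c1O[C@H](c1cc(OC)c(OC)c(OC)c1)[C@H]2C | intermediate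
17 | (2S,3S)-7-methoxy-3-methyl-2-(3,4,5-trimethoxyphenyl)-2,3-dihydro-1-benzofuran-6-ol | COc1c(O)ccc2c1O[C@H](c1cc(OC)c(OC)c(OC)c1)[C@H]2C | intermediate
18 | (2S,3S)-7-methoxy-3-methyl-2-(3,4,5-trimethoxyphenyl)-2,3-dihydro-1-benzofuran-5,6-dione | O=C1C=C2C(=C(OC)C1=O)O[C@H](c1cc(OC)c(OC)c(OC)c1)[C@H]2C | intermediate
19 | allyltributylstannane | C=CC[Sn](CCCC)(CCCC)CCCC | starting material
20 | (2S,3S,5R)-5-allyl-5-hydroxy-7-methoxy-3-methyl-2-(3,4,5-trimethoxyphenyl)-3,5-dihydro-1-benzofuran-6(2H)-one | C=CC[C@@]1(O)C=C2C(=C(OC)C1=O)O[C@H](c1cc(OC)c(OC)c(OC)c1)[C@H]2C | intermediate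
21 | (2S,3S,5R)-5-allyl-5,7-dimethoxy-3-methyl-2-(3,4,5-trimethoxyphenyl)-3,5-dihydro-1-benzofuran-6(2H)-one | C=CC[C@@]1(OC)C=C2C(=C(OC)C1=O)O[C@H](c1cc(OC)c(OC)c(OC)c1)[C@H]2C | target

## Step count and risk

Total step count: 13. Longest linear sequence: 13 steps, from 1 to 21; compounds 4, 7 and 19 are bought.

**Step 12 (the step labelled as a proposed new method).** What may go wrong:
- poor facial selectivity at C5 if the scandium chelate does not hold the quinone rigidly;
- single-electron transfer from the stannane to the Lewis-acid-bound quinone, leading to reduction or O-allylation;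
- conjugate attack at C4;
- ionisation of the C2–O1 bond, which in 18 is a vinylogous benzylic ester;
- migration of the allyl group in the product under Lewis acid.

Fallback, known chemistry: starting from 18, addition of 19 promoted by the achiral Lewis acid BF3·OEt2 in CH2Cl2 at −78 °C, the established 1,2-allylation of ortho-quinones, should give 20 together with its C5 epimer, (2S,3S,5S)-5-allyl-5-hydroxy-7-methoxy-3-methyl-2-(3,4,5-trimethoxyphenyl)-3,5-dihydro-1-benzofuran-6(2H)-one F1. Without substrate bias a near-even mixture must be expected. The diastereomers are separated by chromatography and the route is rejoined at 20.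

**Step 6 (key step).** What may go wrong: nitrogen loss to a free carbene followed by 1,2-hydride shift from C2, which aromatises the ring to the flavone; insertion into the O–H bond of the solvent; secondary photolysis of the electron-rich product. Fallback: starting from 8, oxidative ring contraction with trivalent iodine (PhI(OAc)2, H2SO4 cat., HC(OMe)3/MeOH, 20 °C). The enol ether of the ketal is iodinated at C3 anti to the C2 aryl group, and the same aryl carbon C4a migrates from C4 to C3 as iodobenzene leaves, which gives the trans ester directly with C2 untouched. Competing migration of the C2 aryl group is the known liability of this reaction. It bypasses 9 to 12 and rejoins the route at 13; no compound outside the compound list is formed (F0).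

**Step 5.** What may go wrong: E1cB opening of the lithium enolate to the chalcone phenoxide and re-closure, which erodes the configuration at C2; O- instead of C-trifluoroacetylation. Fallback: starting from 8, acid-mediated nitrosation at C3 (isoamyl nitrite, HCl, THF, 0 °C), which proceeds through the enol and never forms an enolate, gives (2R)-7-(benzyloxy)-3-(hydroxyimino)-8-methoxy-2-(3,4,5-trimethoxyphenyl)-2,3-dihydro-4H-chromen-4-one F2. The Forster reaction (NH2Cl from aqueous NH3 and NaOCl, 0 °C) converts the oxime into the diazo ketone, rejoining at 10.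

**Step 11.** What may go wrong: coupling of the second nitrosodisulfonate radical at the methoxy-bearing C7 with loss of the methyl group, giving the isomeric 6,7-quinone; tautomerisation of the quinone through its C3–H to a quinone methide and on to an aromatic benzofuran, which would erase C3 and C2. Fallback: starting from 17, Casnati–Skattebøl formylation at the only free ortho position (MgCl2, Et3N, paraformaldehyde, MeCN, reflux) gives (2S,3S)-6-hydroxy-7-methoxy-3-methyl-2-(3,4,5-trimethoxyphenyl)-2,3-dihydro-1-benzofuran-5-carbaldehyde F3. Acid-promoted Dakin oxidation (H2O2, boric acid, H2SO4 cat., THF) passes through (2S,3S)-6-hydroxy-7-methoxy-3-methyl-2-(3,4,5-trimethoxyphenyl)-2,3-dihydro-1-benzofuran-5-yl formate F4 to (2S,3S)-7-methoxy-3-methyl-2-(3,4,5-trimethoxyphenyl)-2,3-dihydro-1-benzofuran-5,6-diol F5. Ag2O in Et2O at 0 °C oxidises this catechol to the quinone, rejoining at 18.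

## Further compounds

F1 | step 12 | (2S,3S,5S)-5-allyl-5-hydroxy-7-methoxy-3-methyl-2-(3,4,5-trimethoxyphenyl)-3,5-dihydro-1-benzofuran-6(2H)-one | C=CC[C@]1(O)C=C2C(=C(OC)C1=O)O[C@H](c1cc(OC)c(OC)c(OC)c1)[C@H]2C
F0 | step 6 | none | none
F2 | step 5 | (2R)-7-(benzyloxy)-3-(hydroxyimino)-8-methoxy-2-(3,4,5-trimethoxyphenyl)-2,3-dihydro-4H-chromen-4-one | COc1c(OCc2ccccc2)ccc2c1O[C@H](c1cc(OC)c(OC)c(OC)c1)C(=NO)C2=O
F3 | step 11 | (2S,3S)-6-hydroxy-7-methoxy-3-methyl-2-(3,4,5-trimethoxyphenyl)-2,3-dihydro-1-benzofuran-5-carbaldehyde | COc1c(O)c(C=O)cc2c1O[C@H](c1cc(OC)c(OC)c(OC)c1)[C@H]2C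
F4 | step 11 | (2S,3S)-6-hydroxy-7-methoxy-3-methyl-2-(3,4,5-trimethoxyphenyl)-2,3-dihydro-1-benzofuran-5-yl formate | COc1c(O)c(OC=O)cc2c1O[C@H](c1cc(OC)c(OC)c(OC)c1)[C@H]2C
F5 | step 11 | (2S,3S)-7-methoxy-3-methyl-2-(3,4,5-trimethoxyphenyl)-2,3-dihydro-1-benzofuran-5,6-diol | COc1c(O)c(O)cc2c1O[C@H](c1cc(OC)c(OC)c(OC)c1)[C@H]2C
A1 | alternative 1 | 4-allyl-2-[(1S,2S)-1-(ethynyloxy)-1-(3,4,5-trimethoxyphenyl)propan-2-yl]-4-methoxycyclobut-2-en-1-one (ring carbon 4 unspecified) | C#CO[C@H](c1cc(OC)c(OC)c(OC)c1)[C@@H](C)C1=CC(CC=C)(OC)C1=O
A2 | alternative 1 | (2S,3S,5R)-5-allyl-5-methoxy-3-methyl-2-(3,4,5-trimethoxyphenyl)-3,5-dihydro-1-benzofuran-6(2H)-one | C=CC[C@@]1(OC)C=C2C(=CC1=O)O[C@H](c1cc(OC)c(OC)c(OC)c1)[C@H]2C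
A3 | alternative 2 | 5-[(1S,2S)-1-hydroxy-1-(3,4,5-trimethoxyphenyl)propan-2-yl]-3-methoxybenzene-1,2-diol | O[C@H](c1cc(OC)c(OC)c(OC)c1)[C@@H](C)c1cc(O)c(O)c(OC)c1
A4 | alternative 2 | (2S,3S)-7-methoxy-3-methyl-2-(3,4,5-trimethoxyphenyl)-2,3-dihydro-1-benzofuran-5,6-dione | O=C1C=C2C(=C(OC)C1=O)O[C@H](c1cc(OC)c(OC)c(OC)c1)[C@H]2C
A5 | alternative 3 | 4-{(2R)-2-[2-hydroxy-3-methoxy-4-(methoxymethoxy)phenyl]propyl}-2,6-dimethoxyphenol | COCOc1ccc([C@H](C)Cc2cc(OC)c(O)c(OC)c2)c(O)c1OC
A6 | alternative 3 | 2,6-dimethoxy-4-[(2S,3S)-7-methoxy-6-(methoxymethoxy)-3-methyl-2,3-dihydro-1-benzofuran-2-yl]phenol | COCOc1ccc2c(c1OC)O[C@H](c1cc(OC)c(O)c(OC)c1)[C@H]2C
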